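**Strategy.** The tricycle is unravelled through the C7 carbonyl, which lies 1,3 to O‑9 (aldol retron) and 1,5 to the C1 ketone through C6–C5–C11 (Michael retron). Rings: A = cyclohexanone C1–C4/C10/C11; B = seven‑membered C4–C10; C = cyclobutane C4/C5/C11/C10. One silyl triflate‑triggered cascade on a monocyclic cyclohexenone carrying a C9 aldehyde and a C5 alkylidene acetoacetate closes C8–C9 and then C5–C11. This forges rings B and C and three stereocentres. The precursor comes from a Diels–Alder reaction of a menthyloxy butenolide; a bridging lactone later relays C9 to C6 and C7.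

Key step: step 5

Remark (locants, longipinane numbering): C1 ring ketone, C2 CH2, C3 CH(CH3) (methyl = C15), C4 and C11 cyclobutane CH flanking ring A, C5 cyclobutane CH bonded to C6, C6 quaternary (C12 = oxygenated carbon, C13 = methyl), C7 CH–O, C8 CH2, C9 CH–O, C10 quaternary (methyl = C14). In the target O‑9 and C12 lie on the C11 side of ring B; O‑7 and C13 lie on the C4 side. Compounds 11–13 lack C13 and C15 (13,15-dinor); compounds 14–19 lack C15 (15-nor).

Remark (assumption): the two C5 epimers of acetal 3 are assumed to equilibrate under acid and to be separable by crystallisation, as is usual for γ‑alkoxybutenolides; the epimer needed is the (5S) one.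

**Step 1**
Reactants: 1 5-hydroxy-4-methylfuran-2(5H)-one; 2 (+)-menthol
Product: 3 (5S)-4-methyl-5-[(1S,2R,5S)-menthyloxy]furan-2(5H)-one
Conditions: camphorsulfonic acid (cat.), toluene, reflux (Dean–Stark); crystallise, re-equilibrate mother liquor
Reagents that add atoms: none
Why: Acid-catalysed acetalisation of the pseudo-acid should give both C5 epimers, which interconvert under the acidic conditions, so the (5S) epimer can be collected by crystallisation; this acetal carbon steers the next step and later becomes the C9 aldehyde.

**Step 2**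
Reactants: 3 (5S)-menthyloxy butenolide; 4 (E)-1-methoxy-3-(trimethylsilyloxy)buta-1,3-diene
Product: 5 cis-fused 3-(menthyloxy)-7-methoxy-3a-methyl-5-(trimethylsilyloxy)-3a,4,7,7a-tetrahydro-2-benzofuran-1(3H)-one
Conditions: toluene, 130 °C, sealed tube
Reagents that add atoms: none
Why: Diels–Alder reaction in which the nucleophilic CH2 terminus of the siloxydiene bonds to the β-carbon of the butenolide (future quaternary C10) and the diene approaches anti to the menthyloxy group, so C10 and C4 should be set as a cis pair in the configuration of the target.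

**Step 3**
Reactants: 5 Diels–Alder adduct
Product: 7 lactol enone 3-hydroxy-1-(menthyloxy)-7a-methyl-1,3,3a,7a-tetrahydro-2-benzofuran-6(7H)-one, via lactol silyl enol ether 6 (not isolated)
Conditions: i-Bu2AlH, CH2Cl2, −78 °C; then 0.1 M HCl, THF, 0 °C
Reagents that add atoms: none
Why: Hydride reduction of the lactone to the lactol is carried out while the enone is still masked as the silyl enol ether, and the brief dilute-acid treatment then hydrolyses the enol ether and eliminates methanol (E1cB) to unveil the cyclohexenone without touching C4 and C10.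

**Step 4**
Reactants: 7 lactol enone; 8 methyl acetoacetate
Product: 9 methyl 2-acetyl-3-[(1S,6S)-6-formyl-6-methyl-4-oxocyclohex-2-en-1-yl]prop-2-enoate (E/Z mixture)
Conditions: ethylenediammonium diacetate (cat.), 4 Å MS, CH2Cl2, 0 °C → rt
Reagents that add atoms: none
Why: Knoevenagel condensation at the ring-opened lactol carbon (C5); the menthyl hemiacetal left at C9 collapses to the hindered neopentyl aldehyde, which should not condense, and the mild buffer should leave C4 intact.

**Step 5**
Reactants: 9 keto aldehyde with alkylidene acetoacetate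
Product: 12 methyl 7,9-bis(tert-butyldimethylsilyloxy)-1-oxo-13,15-dinorlongipina-2,6-dien-12-oate, via bis(silyl dienol ether) 10 (not isolated), via bicyclic aldol silyl ether 11 (not isolated)
Conditions: Et3N (2.0 equiv), TBSOTf (2.3 equiv), CH2Cl2, −78 → −10 °C
Reagents that add atoms: tert-butyldimethylsilyl trifluoromethanesulfonate (two molecules are incorporated), CC(C)(C)[Si](C)(C)OS(=O)(=O)C(F)(F)F
Why: Triethylamine (limiting) and TBSOTf convert both enolisable ketones into siloxydienes (10), which switches off both enone acceptors and leaves the silyl-activated, non-enolisable C9 aldehyde as the only electrophile; the terminal CH2 (C8) of the 2-siloxydiene adds to it in an intramolecular Mukaiyama aldol reaction (7-exo-trig at C9=O) that closes ring B and regenerates the alkylidene β-keto ester in 11, after which the cross-conjugated dienol silane of ring A adds through C11 to C5 in a ring-bridging Mukaiyama–Michael reaction (4-exo-trig) with silyl transfer to O-7. The closest known reaction types are silyl triflate/amine-promoted intramolecular Michael–aldol cascades and γ-selective Mukaiyama aldol reactions of acetoacetate-derived siloxydienes. C9 is set in the aldol step, where the bulky silylated oxygen should take the open sector next to the flat sp2 C11 (trans to the angular C10 methyl on ring B) and not the one next to the substituted C4, but this is the least secure selectivity of the step; C5 and C11 are dictated by the ring fusion, because C5 is held in the seven-membered ring cis-fused at C4–C10 and can reach C11 on one face only. The step needs enolisation at C11 and at the acetyl methyl only (C2/C3 are sp2, C4–H is hindered, and no base remains after two silylations, so the 0.3 equiv of TBSOTf acts as Lewis acid), the alkylidene isomer with ring A cis to the acetyl branch (the isomers should interconvert by reversible amine addition), and a favourable equilibrium for the cyclobutane closure, which the doubly activated acceptor and the conjugated β-silyloxy enoate product are meant to provide.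

**Step 6**
Reactants: 12 tricyclic bis-silyl compound
Product: 13 methyl 9-hydroxy-1,7-dioxo-13,15-dinorlongipin-2-en-12-oate (keto/enol tautomers)
Conditions: HF·pyridine, pyridine, THF, 0 °C → rt
Reagents that add atoms: none
Why: Fluoride desilylation cleaves the silyl enol ether and the secondary silyl ether under weakly acidic conditions that should avoid retro-aldol and retro-Michael opening.

**Step 7**
Reactants: 13 δ-hydroxy β-keto ester
Product: 15 1,7-dioxo-15-norlongipin-2-en-12,9-olide, via C6-methylated hydroxy keto ester 14 (not isolated)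
Conditions: LiN(SiMe3)2 (2.3 equiv), THF, −78 °C; MeI, −78 °C → rt; aq. NH4Cl
Reagents that add atoms: iodomethane, CI
Why: C-Alkylation of the alkoxide/β-keto ester enolate dianion (Fráter–Seebach-type chelate control), in which the cyclobutane carbon C11 on C5 and the lithium held between O-9 and the enolate oxygen should both block the C6 face on the C11 side so that methyl enters from the C4 side, and only this epimer has the ester cis to the alkoxide and closes the bridging δ-lactone (intramolecular transesterification).

**Step 8**
Reactants: 15 keto lactone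
Product: 17 15-norlongipin-2-ene-1,7,9,12-tetraol, via dihydroxy lactone 16 (not isolated)
Conditions: i-Bu2AlH (excess), CH2Cl2, −78 °C → rt; aq. KNaC4H4O6
Reagents that add atoms: none
Why: Hydride reduction in which the C7 ketone is attacked first from the face next to the flat lactone bridge (the other face is screened by H-4), which should place O-7 on the C4 side, anti to O-9; excess reagent then opens the lactone to the C9/C12 diol and reduces the enone carbonyl 1,2.

**Step 9**
Reactants: 17 tetraol
Product: 18 7,9,12-trihydroxy-15-norlongipin-2-en-1-one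
Conditions: MnO2, CH2Cl2, rt
Reagents that add atoms: none
Why: Chemoselective allylic oxidation should restore the enone and leave the three saturated alcohols untouched.

**Step 10**
Reactants: 18 enone triol
Product: 19 12-(tert-butyldimethylsilyloxy)-7,9-dihydroxy-15-norlongipin-2-en-1-one
Conditions: TBSCl, imidazole, DMF, 0 °C
Reagents that add atoms: tert-butyldimethylsilyl chloride, CC(C)(C)[Si](C)(C)Cl
Why: Selective silylation of the primary hydroxyl over the two hindered secondary hydroxyls.

**Step 11**
Reactants: 19 enone diol silyl ether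
Product: 20 12-(tert-butyldimethylsilyloxy)-7,9-dihydroxylongipinan-1-one
Conditions: Me2CuLi (from MeLi and CuI, excess), Et2O, −40 → 0 °C; aq. NH4Cl
Reagents that add atoms: lithium dimethylcuprate, [Li+].C[Cu-]C
Why: Cuprate conjugate addition to the bicyclo[3.1.1]heptenone from the face of the CH bridge C5, anti to the methyl-bearing bridge C10, which should set C3 with its methyl cis to C5; the excess reagent covers the two free hydroxyls.

**Step 12**
Reactants: 20 keto diol silyl ether; 21 angelic acid (3.0 equiv used, two molecules are incorporated)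
Product: 23 7,9-bis(angeloyloxy)-12-(tert-butyldimethylsilyloxy)longipinan-1-one, via angelic 2,4,6-trichlorobenzoic anhydride 22 (not isolated)
Conditions: 21 (3.0 equiv), 2,4,6-trichlorobenzoyl chloride (3.0 equiv), Et3N (3.3 equiv), toluene, rt; then 20 (1.0 equiv), 80 °C
Reagents that add atoms: angelic acid (the second molecule of 21 that is incorporated), C/C=C(/C)C(=O)O; 2,4,6-trichlorobenzoyl chloride (its atoms stay only in intermediate 22), O=C(Cl)c1c(Cl)cc(Cl)cc1Cl
Why: Yamaguchi esterification in which each of the two hindered secondary hydroxyls (O-7 and O-9) is acylated by one molecule of the preformed mixed anhydride at its less hindered angeloyl carbonyl, run in toluene without DMAP so that the (Z)-2-methylbut-2-enoyl groups should not isomerise to the tigloyl isomer.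

**Step 13**
Reactants: 23 bis-angelate silyl ether
Product: 24 7,9-bis(angeloyloxy)-12-hydroxylongipinan-1-one (CNP0287707.1)
Conditions: HF·pyridine, pyridine, THF, 0 °C → rt
Reagents that add atoms: none
Why: Acidic fluoride desilylation of the primary silyl ether in a non-basic medium, which should prevent 1,3-acyl migration from O-7 to O-12 and E/Z isomerisation.

**Compound list**

1 | 5-hydroxy-4-methylfuran-2(5H)-one | CC1=CC(=O)OC1O | starting material
2 | (+)-menthol, (1S,2R,5S)-5-methyl-2-(propan-2-yl)cyclohexan-1-ol | O[C@H]1C[C@@H](C)CC[C@@H]1C(C)C | starting material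
3 | (5S)-4-methyl-5-[(1S,2R,5S)-menthyloxy]furan-2(5H)-one | CC1=CC(=O)O[C@@H]1O[C@H]2C[C@@H](C)CC[C@@H]2C(C)C | intermediate
4 | (E)-1-methoxy-3-(trimethylsilyloxy)buta-1,3-diene | CO/C=C/C(=C)O[Si](C)(C)C | starting material
5 | cis-fused 3-(menthyloxy)-7-methoxy-3a-methyl-5-(trimethylsilyloxy)-3a,4,7,7a-tetrahydro-2-benzofuran-1(3H)-one (methoxy carbon unassigned) | COC1C=C(O[Si](C)(C)C)C[C@]2(C)[C@@H](O[C@H]3C[C@@H](C)CC[C@@H]3C(C)C)OC(=O)[C@H]12 | intermediate
6 | lactol of 5 (lactol carbon unassigned) | COC1C=C(O[Si](C)(C)C)C[C@]2(C)[C@@H](O[C@H]3C[C@@H](C)CC[C@@H]3C(C)C)OC(O)[C@H]12 | intermediate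
7 | lactol enone, 3-hydroxy-1-(menthyloxy)-7a-methyl-1,3,3a,7a-tetrahydro-2-benzofuran-6(7H)-one | O=C1C=C[C@H]2C(O)O[C@H](O[C@H]3C[C@@H](C)CC[C@@H]3C(C)C)[C@@]2(C)C1 | intermediate
8 | methyl acetoacetate | CC(=O)CC(=O)OC | starting material
9 | methyl 2-acetyl-3-[(1S,6S)-6-formyl-6-methyl-4-oxocyclohex-2-en-1-yl]prop-2-enoate (E/Z mixture; formyl cis to side chain) | O=C[C@@]1(C)CC(=O)C=C[C@H]1C=C(C(C)=O)C(=O)OC | intermediate
10 | methyl (E)-3-[4-(tert-butyldimethylsilyloxy)-6-formyl-6-methylcyclohexa-2,4-dien-1-yl]-2-[1-(tert-butyldimethylsilyloxy)ethenyl]prop-2-enoate | O=C[C@@]1(C)C=C(O[Si](C)(C)C(C)(C)C)C=C[C@H]1/C=C(/C(=O)OC)C(=C)O[Si](C)(C)C(C)(C)C | intermediate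
11 | methyl 1,9-bis(tert-butyldimethylsilyloxy)-7-oxo-13,15-dinor-5,11-secolongipina-1(11),2,5-trien-12-oate (cis-fused rings A/B) | CC(C)(C)[Si](C)(C)OC1=C[C@]2(C)[C@H](O[Si](C)(C)C(C)(C)C)CC(=O)C(C(=O)OC)=C[C@@H]2C=C1 | intermediate
12 | methyl 7,9-bis(tert-butyldimethylsilyloxy)-1-oxo-13,15-dinorlongipina-2,6-dien-12-oate | CC(C)(C)[Si](C)(C)OC1=C(C(=O)OC)[C@@H]2[C@H]3C(=O)C=C[C@@H]2[C@@]3(C)[C@H](O[Si](C)(C)C(C)(C)C)C1 | intermediate
13 | methyl 9-hydroxy-1,7-dioxo-13,15-dinorlongipin-2-en-12-oate (C6 epimerisable, drawn as keto form) | O=C1C(C(=O)OC)[C@@H]2[C@H]3C(=O)C=C[C@@H]2[C@@]3(C)[C@H](O)C1 | intermediate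
14 | methyl 9-hydroxy-1,7-dioxo-15-norlongipin-2-en-12-oate (C6 quaternary, ester cis to O-9) | O=C1[C@](C)(C(=O)OC)[C@@H]2[C@H]3C(=O)C=C[C@@H]2[C@@]3(C)[C@H](O)C1 | intermediate
15 | 1,7-dioxo-15-norlongipin-2-en-12,9-olide | O=C1C[C@H]2OC(=O)[C@]1(C)[C@@H]3[C@H]4C(=O)C=C[C@@H]3[C@@]24C | intermediate
16 | 1,7-dihydroxy-15-norlongipin-2-en-12,9-olide (C1 unassigned) | O[C@@H]1C[C@H]2OC(=O)[C@]1(C)[C@@H]3[C@H]4C(O)C=C[C@@H]3[C@@]24C | intermediate
17 | 15-norlongipin-2-ene-1,7,9,12-tetraol (C1 unassigned) | O[C@@H]1C[C@@H](O)[C@]2(C)[C@@H]3[C@@H]([C@H]2C(O)C=C3)[C@@]1(C)CO | intermediate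
18 | 7,9,12-trihydroxy-15-norlongipin-2-en-1-one | O[C@@H]1C[C@@H](O)[C@]2(C)[C@@H]3[C@@H]([C@H]2C(=O)C=C3)[C@@]1(C)CO | intermediate
19 | 12-(tert-butyldimethylsilyloxy)-7,9-dihydroxy-15-norlongipin-2-en-1-one | O[C@@H]1C[C@@H](O)[C@]2(C)[C@@H]3[C@@H]([C@H]2C(=O)C=C3)[C@@]1(C)CO[Si](C)(C)C(C)(C)C | intermediate
20 | 12-(tert-butyldimethylsilyloxy)-7,9-dihydroxylongipinan-1-one | O[C@@H]1C[C@@H](O)[C@]2(C)[C@@H]3[C@@H]([C@H]2C(=O)C[C@H]3C)[C@@]1(C)CO[Si](C)(C)C(C)(C)C | intermediate
21 | angelic acid, (Z)-2-methylbut-2-enoic acid | C/C=C(/C)C(=O)O | starting material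
22 | (Z)-2-methylbut-2-enoic 2,4,6-trichlorobenzoic anhydride | C/C=C(/C)C(=O)OC(=O)c1c(Cl)cc(Cl)cc1Cl | intermediate
23 | 7,9-bis(angeloyloxy)-12-(tert-butyldimethylsilyloxy)longipinan-1-one | C/C=C(/C)C(=O)O[C@@H]1C[C@@H](OC(=O)/C(C)=C\C)[C@]2(C)[C@@H]3[C@@H]([C@H]2C(=O)C[C@H]3C)[C@@]1(C)CO[Si](C)(C)C(C)(C)C | intermediate
24 | 7,9-bis(angeloyloxy)-12-hydroxylongipinan-1-one, CNP0287707.1 | C/C=C(/C)C(=O)O[C@@H]1C[C@@H](OC(=O)/C(C)=C\C)[C@]2(C)[C@@H]3[C@@H]([C@H]2C(=O)C[C@H]3C)[C@@]1(C)CO | target

**Totals.** 13 steps; longest linear sequence 13 steps (from 1).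

**Steps most likely to fail**

Step 5. The four-membered ring closure is a reversible conjugate addition and may not be favoured under neutral silyl-transfer conditions. The cascade may also stall if the alkylidene isomers do not interconvert or the C7 ketone is re-silylated, and facial selectivity of the aldol at C9 may be low. Fallback: the two bond formations are staged and the ring closure is made anionic with a thermodynamic sink. Setting out from 9, silylation and aldol closure are run at −78 °C and quenched cold, and the bicyclic silyl dienol ether 11 is isolated. One equivalent of anhydrous Bu4NF in THF at −78 °C then releases the regiodefined C11 dienolate, which should close the cyclobutane by 4-exo-trig Michael addition because the product is the stabilised β-keto ester enolate. Protonation gives methyl 9-(tert-butyldimethylsilyloxy)-1,7-dioxo-13,15-dinorlongipin-2-en-12-oate F1, and HF·pyridine converts it into 13, where the route is rejoined.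

Step 2. The β,β-disubstituted butenolide may be too unreactive, and the diene may decompose or the regio- and facial selectivity may erode at the temperature needed. Fallback: a stepwise anionic annulation replaces the cycloaddition. Setting out from 3, the kinetic lithium dienolate of (E)-4-methoxybut-3-en-2-one (LiN(i-Pr)2, THF, −78 °C) adds 1,4 to the butenolide anti to the menthyloxy group. The lactone enolate then closes onto the vinylogous ester (intramolecular Michael addition), and Me3SiCl traps the ketone enolate to give 5 directly, with no new isolated compound.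

Step 7. Facial selectivity of the C-methylation may be poor, the alkoxide may be O-methylated or open by retro-aldol cleavage, and lactonisation may fail. Fallback: the hydroxyl is kept protected, so that steric control replaces the dianion chemistry and lactonisation becomes a separate step. Setting out from 12, only the silyl enol ether is cleaved with anhydrous benzyltrimethylammonium fluoride (1.1 equiv) in THF at −40 °C in the presence of MeI (fluoride-promoted alkylation of a silyl enol ether). The ammonium enolate should be C-methylated from the face remote from C11 and from the bulky C9 silyloxy group, giving methyl 9-(tert-butyldimethylsilyloxy)-1,7-dioxo-15-norlongipin-2-en-12-oate F2. HF·pyridine then frees the hydroxyl to give 14, and DBU (cat.) in toluene closes the lactone to 15, where the route is rejoined.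

**Further compounds**

F0 | step 2 | none | none
F1 | step 5 | methyl 9-(tert-butyldimethylsilyloxy)-1,7-dioxo-13,15-dinorlongipin-2-en-12-oate | O=C1C(C(=O)OC)[C@@H]2[C@H]3C(=O)C=C[C@@H]2[C@@]3(C)[C@H](O[Si](C)(C)C(C)(C)C)C1
F2 | step 7 | methyl 9-(tert-butyldimethylsilyloxy)-1,7-dioxo-15-norlongipin-2-en-12-oate | O=C1[C@](C)(C(=O)OC)[C@@H]2[C@H]3C(=O)C=C[C@@H]2[C@@]3(C)[C@H](O[Si](C)(C)C(C)(C)C)C1
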